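A direct plan would build each flavone from an ortho-hydroxyacetophenone by chalcone condensation and oxidative closure of the pyranone at O1–C2. It would hydroxylate the dibenzyl ether A1 of phloroacetophenone with persulfate to hydroquinone A2, carry A2 to 6-hydroxyflavone A3, arylate A3 with 4-fluorobenzaldehyde to aldehyde A4, and repeat the chalcone sequence on A4. Its weakest steps would be the persulfate hydroxylation (low conversion, and the new hydroxyl needs a protection and deprotection pair), the SNAr at the hindered 6-hydroxyl of a base-sensitive flavone at high temperature, and the second aldol condensation in concentrated KOH, which can open the pyranone already present.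

The route rests on cutting both pyranone rings at the aryl ketone bond C4–C4a and not at O1–C2. Two phenoxide additions to aryl propiolates and one copper-catalysed ether coupling give an acyclic bis(3-aryloxycinnamic acid), and one twofold intramolecular Friedel–Crafts acylation then closes both rings C. The step exploits the twofold symmetry of ring A of unit 1, the 2-(4-methoxyphenyl)chromenone (the ring that carries the C6 aryloxy group between the C5 and C7 oxygens): both carbons ortho to its enol-ether oxygen are equivalent, so only the 5,6,7-pattern can form. The C6 oxygen comes from a formyl group, not from persulfate; the hindered ether is made before any pyranone exists; no chalcone, hydroxide or I2/DMSO touches a flavone.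

Key step: step 7

Remark: unit 2 is the chromenone whose 2-aryl group carries the ether bridge; atom numbers are those of the chromenones.
Assumption: alkynoates 4 and 8 are taken as catalogue compounds; each would otherwise be one Sonogashira coupling of the aryl iodide with ethyl propiolate away.
Remark: the enol ethers are drawn as the Z isomers expected from anti addition; E/Z mixtures would be carried on, since step 7 should be indifferent to this geometry.

Step 1
Reactants: 1 3,5-bis(benzyloxy)phenol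
Product: 3 2,6-bis(benzyloxy)-4-hydroxybenzaldehyde, via iminium chloride 2 (not isolated)
Conditions: POCl3 (1.5 equiv), DMF (5 equiv), MeCN, 0 °C to rt; then H2O, rt
Reagents that add atoms: N,N-dimethylformamide, CN(C)C=O; water, O
Why: Vilsmeier–Haack formylation, in which the chloroiminium ion should attack mainly para to the free hydroxyl (between the two benzyloxy groups), as it does with 3,5-dimethoxyphenol, and the less polar, chelated ortho isomer is removed by crystallisation.

Step 2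
Reactants: 3 2,6-bis(benzyloxy)-4-hydroxybenzaldehyde; 4 ethyl 3-(4-methoxyphenyl)prop-2-ynoate
Product: 5 ethyl (2Z)-3-[3,5-bis(benzyloxy)-4-formylphenoxy]-3-(4-methoxyphenyl)prop-2-enoate
Conditions: Cs2CO3 (0.3 equiv), DMF, 80 °C, under argon
Reagents that add atoms: none
Why: Base-mediated oxa-Michael (conjugate) addition of the phenoxide to the alkynoate, where anti protonation of the vinyl anion should give mainly the Z enol ether and the hindered, non-enolisable aldehyde is inert.

Step 3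
Reactants: 5 ethyl (2Z)-3-[3,5-bis(benzyloxy)-4-formylphenoxy]-3-(4-methoxyphenyl)prop-2-enoate
Product: 7 ethyl (2Z)-3-[3,5-bis(benzyloxy)-4-hydroxyphenoxy]-3-(4-methoxyphenyl)prop-2-enoate, via aryl formate 6 (not isolated)
Conditions: mCPBA (1.3 equiv), CH2Cl2, 0 °C to rt; aq NaHCO3 wash; then Et3N (0.2 equiv), EtOH, rt
Reagents that add atoms: 3-chloroperoxybenzoic acid, OOC(=O)c1cccc(Cl)c1
Why: Dakin-type Baeyer–Villiger oxidation, in which the electron-rich 2,6-dialkoxyaryl group migrates and amine-catalysed ethanolysis cleaves the formate, so that the formyl group is exchanged for the hydroxyl that becomes the C6 oxygen, while the push–pull enol ether should be too electron-poor to be epoxidised.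

Step 4
Reactants: 1 3,5-bis(benzyloxy)phenol; 8 ethyl 3-(4-iodophenyl)prop-2-ynoate
Product: 9 ethyl (2Z)-3-[3,5-bis(benzyloxy)phenoxy]-3-(4-iodophenyl)prop-2-enoate
Conditions: Cs2CO3 (0.3 equiv), DMF, 50 °C, under argon
Reagents that add atoms: none
Why: The same oxa-Michael addition, easier here because phenol 1 is the better nucleophile, with the aryl iodide untouched in the absence of a metal.

Step 5
Reactants: 7 ethyl (2Z)-3-[3,5-bis(benzyloxy)-4-hydroxyphenoxy]-3-(4-methoxyphenyl)prop-2-enoate; 9 ethyl (2Z)-3-[3,5-bis(benzyloxy)phenoxy]-3-(4-iodophenyl)prop-2-enoate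
Product: 10 ethyl (2Z)-3-{3,5-bis(benzyloxy)-4-[4-{(1Z)-1-[3,5-bis(benzyloxy)phenoxy]-3-ethoxy-3-oxoprop-1-en-1-yl}phenoxy]phenoxy}-3-(4-methoxyphenyl)prop-2-enoate
Conditions: CuI (10 mol%), picolinic acid (20 mol%), K3PO4 (2 equiv), DMSO, 85 °C, under argon
Reagents that add atoms: none
Why: Ullmann-type copper-catalysed C–O coupling with picolinic acid as ligand, a system that accepts phenols with two ortho substituents, on a substrate in which any ester hydrolysis by the phosphate would be harmless because step 6 follows.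

Step 6
Reactants: 10 the diester of step 5
Product: 11 (2Z)-3-{3,5-bis(benzyloxy)-4-[4-{(1Z)-1-[3,5-bis(benzyloxy)phenoxy]-2-carboxyethenyl}phenoxy]phenoxy}-3-(4-methoxyphenyl)prop-2-enoic acid
Conditions: LiOH·H2O (6 equiv), THF/MeOH/H2O 3:1:1, 40 °C; then 1 M HCl to pH 3, 0 °C
Reagents that add atoms: lithium hydroxide, [Li+].[OH-]
Why: Saponification of the two vinylogous carbonate esters, which is known to give 3-aryloxycinnamic acids with the aryloxy group retained when the acidification is kept cold and mild.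

Step 7 (key step)
Reactants: 11 the diacid of step 6
Product: 13 5,7-bis(benzyloxy)-6-{4-[5,7-bis(benzyloxy)-4-oxo-4H-chromen-2-yl]phenoxy}-2-(4-methoxyphenyl)-4H-chromen-4-one, via bis(acid chloride) 12 (not isolated)
Conditions: (COCl)2 (3 equiv), DMF (2 mol%), CH2Cl2, 0 °C to rt; evaporate; (CF3)2CHOH (0.01 M), rt; aq NaHCO3
Reagents that add atoms: none
Why: Twofold intramolecular Friedel–Crafts acylation: in the ionising, hydrogen-bond-donating solvent each acid chloride gives an acylium ion that is a vinylogous oxocarbenium (ketene–oxocarbenium form), which attacks the ring carbon ortho to its own enol-ether oxygen and re-aromatises by loss of a proton. The closest known reactions are the acid-mediated cyclisation of 3-aryloxycinnamic acids to flavones and the acylation of electron-rich arenes by acid chlorides in hexafluoropropan-2-ol without a Lewis acid. Both pyranone rings close at C4–C4a as six-membered rings by 6-exo-dig attack of the arene on the acylium carbon (equivalently a 6π closure of the ketene form), and no stereocentre is formed. The step needs regioselectivity, which symmetry secures: in ring A of unit 1 the two carbons ortho to the enol-ether oxygen are equivalent (benzyloxy groups at the future C5 and C7 flank the aryloxy group at the future C6), and in ring A of unit 2 the only carbons within reach are the two equivalent ones between the enol-ether oxygen and a benzyloxy group. Enol-ether geometry should not matter, because rotation about the former C=C bond in the ketene–oxocarbenium form lets E isomers converge, while closure onto the C-aryl rings (indenone formation) is disfavoured since their ortho carbons are meta to the donor oxygen. High dilution should hold back intermolecular acylation and the absence of a Lewis acid should keep the benzyl ethers in place, and partial loss of a chelated C5 benzyl group would be harmless because step 8 removes all four.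

Step 8
Reactants: 13 5,7-bis(benzyloxy)-6-{4-[5,7-bis(benzyloxy)-4-oxo-4H-chromen-2-yl]phenoxy}-2-(4-methoxyphenyl)-4H-chromen-4-one
Product: 14 cryptomerin A
Conditions: H2 (1 atm), 10% Pd/C, THF/MeOH 1:1, rt
Reagents that add atoms: none
Why: Catalytic hydrogenolysis of the four benzylic C–O bonds, which should leave the aryl methyl ether, the diaryl ether and the pyranone C2=C3 bonds untouched at 1 atm and rt.

Compound list
1 | 3,5-bis(benzyloxy)phenol | Oc1cc(OCc2ccccc2)cc(OCc3ccccc3)c1 | starting material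
2 | {[2,6-bis(benzyloxy)-4-hydroxyphenyl]methylidene}dimethyliminium chloride | C[N+](C)=Cc1c(OCc2ccccc2)cc(O)cc1OCc3ccccc3.[Cl-] | intermediate
3 | 2,6-bis(benzyloxy)-4-hydroxybenzaldehyde | O=Cc1c(OCc2ccccc2)cc(O)cc1OCc3ccccc3 | intermediate
4 | ethyl 3-(4-methoxyphenyl)prop-2-ynoate | CCOC(=O)C#Cc1ccc(OC)cc1 | starting material
5 | ethyl (2Z)-3-[3,5-bis(benzyloxy)-4-formylphenoxy]-3-(4-methoxyphenyl)prop-2-enoate | CCOC(=O)/C=C(\Oc1cc(OCc2ccccc2)c(C=O)c(OCc3ccccc3)c1)c4ccc(OC)cc4 | intermediate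
6 | ethyl (2Z)-3-[3,5-bis(benzyloxy)-4-(formyloxy)phenoxy]-3-(4-methoxyphenyl)prop-2-enoate | CCOC(=O)/C=C(\Oc1cc(OCc2ccccc2)c(OC=O)c(OCc3ccccc3)c1)c4ccc(OC)cc4 | intermediate
7 | ethyl (2Z)-3-[3,5-bis(benzyloxy)-4-hydroxyphenoxy]-3-(4-methoxyphenyl)prop-2-enoate | CCOC(=O)/C=C(\Oc1cc(OCc2ccccc2)c(O)c(OCc3ccccc3)c1)c4ccc(OC)cc4 | intermediate
8 | ethyl 3-(4-iodophenyl)prop-2-ynoate | CCOC(=O)C#Cc1ccc(I)cc1 | starting material
9 | ethyl (2Z)-3-[3,5-bis(benzyloxy)phenoxy]-3-(4-iodophenyl)prop-2-enoate | CCOC(=O)/C=C(\Oc1cc(OCc2ccccc2)cc(OCc3ccccc3)c1)c4ccc(I)cc4 | intermediate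
10 | ethyl (2Z)-3-{3,5-bis(benzyloxy)-4-[4-{(1Z)-1-[3,5-bis(benzyloxy)phenoxy]-3-ethoxy-3-oxoprop-1-en-1-yl}phenoxy]phenoxy}-3-(4-methoxyphenyl)prop-2-enoate | CCOC(=O)/C=C(\Oc1cc(OCc2ccccc2)c(Oc3ccc(cc3)/C(Oc4cc(OCc5ccccc5)cc(OCc6ccccc6)c4)=C/C(=O)OCC)c(OCc7ccccc7)c1)c8ccc(OC)cc8 | intermediate
11 | (2Z)-3-{3,5-bis(benzyloxy)-4-[4-{(1Z)-1-[3,5-bis(benzyloxy)phenoxy]-2-carboxyethenyl}phenoxy]phenoxy}-3-(4-methoxyphenyl)prop-2-enoic acid | OC(=O)/C=C(\Oc1cc(OCc2ccccc2)c(Oc3ccc(cc3)/C(Oc4cc(OCc5ccccc5)cc(OCc6ccccc6)c4)=C/C(O)=O)c(OCc7ccccc7)c1)c8ccc(OC)cc8 | intermediate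
12 | (2Z)-3-{3,5-bis(benzyloxy)-4-[4-{(1Z)-1-[3,5-bis(benzyloxy)phenoxy]-3-chloro-3-oxoprop-1-en-1-yl}phenoxy]phenoxy}-3-(4-methoxyphenyl)prop-2-enoyl chloride | ClC(=O)/C=C(\Oc1cc(OCc2ccccc2)c(Oc3ccc(cc3)/C(Oc4cc(OCc5ccccc5)cc(OCc6ccccc6)c4)=C/C(Cl)=O)c(OCc7ccccc7)c1)c8ccc(OC)cc8 | intermediate
13 | 5,7-bis(benzyloxy)-6-{4-[5,7-bis(benzyloxy)-4-oxo-4H-chromen-2-yl]phenoxy}-2-(4-methoxyphenyl)-4H-chromen-4-one | COc1ccc(-c2cc(=O)c3c(OCc4ccccc4)c(Oc5ccc(-c6cc(=O)c7c(OCc8ccccc8)cc(OCc9ccccc9)cc7o6)cc5)c(OCc4ccccc4)cc3o2)cc1 | intermediate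
14 | cryptomerin A, 6-[4-(5,7-dihydroxy-4-oxo-4H-chromen-2-yl)phenoxy]-5,7-dihydroxy-2-(4-methoxyphenyl)-4H-chromen-4-one (achiral) | COc1ccc(-c2cc(=O)c3c(O)c(Oc4ccc(-c5cc(=O)c6c(O)cc(O)cc6o5)cc4)c(O)cc3o2)cc1 | target

Total step count: 8
Longest linear sequence: 7 (steps 1, 2, 3, 5, 6, 7, 8; step 4 is a one-step branch)

Steps most likely to fail

Step 7. The closure onto ring A of unit 1, whose acylium ion is stabilised by the anisyl group, may lag behind the closure of unit 2, so that intermolecular acylation and acid-induced loss or migration of benzyl groups compete while the half-closed material waits. The fallback would split the twofold closure and would set out from 9. Saponification (LiOH, then cold HCl) would give (2Z)-3-[3,5-bis(benzyloxy)phenoxy]-3-(4-iodophenyl)prop-2-enoic acid F1. Its acid chloride, (2Z)-3-[3,5-bis(benzyloxy)phenoxy]-3-(4-iodophenyl)prop-2-enoyl chloride F2, would close in hexafluoropropan-2-ol to 5,7-bis(benzyloxy)-2-(4-iodophenyl)-4H-chromen-4-one F3. Copper-catalysed coupling of F3 with phenol 7 under the conditions of step 5 would give ethyl (2Z)-3-(3,5-bis(benzyloxy)-4-{4-[5,7-bis(benzyloxy)-4-oxo-4H-chromen-2-yl]phenoxy}phenoxy)-3-(4-methoxyphenyl)prop-2-enoate F4, and saponification would give the corresponding acid, (2Z)-3-(3,5-bis(benzyloxy)-4-{4-[5,7-bis(benzyloxy)-4-oxo-4H-chromen-2-yl]phenoxy}phenoxy)-3-(4-methoxyphenyl)prop-2-enoic acid F5. The single remaining closure, through the acid chloride (2Z)-3-(3,5-bis(benzyloxy)-4-{4-[5,7-bis(benzyloxy)-4-oxo-4H-chromen-2-yl]phenoxy}phenoxy)-3-(4-methoxyphenyl)prop-2-enoyl chloride F6, could then be forced with SnCl4 at −78 °C if needed, and would come back to the route at 13.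

Step 5. Ligand exchange at copper may be slow for a phenoxide flanked by two benzyloxy groups, so that oxidation of the electron-rich phenol or exchange of aryloxy groups at the enol ethers takes over. The fallback would be metal-free and would set out from 7. SNAr on 4-fluorobenzaldehyde (K2CO3, DMF, 90 °C) would give ethyl (2Z)-3-[3,5-bis(benzyloxy)-4-(4-formylphenoxy)phenoxy]-3-(4-methoxyphenyl)prop-2-enoate F7. Wittig olefination with Ph3P=C(Br)CO2Et (toluene, 80 °C) would give ethyl (2Z)-2-bromo-3-(4-{2,6-bis(benzyloxy)-4-[(1Z)-3-ethoxy-1-(4-methoxyphenyl)-3-oxoprop-1-en-1-yl]oxyphenoxy}phenyl)prop-2-enoate F8. Treatment of F8 with phenol 1 and Cs2CO3 in DMF at 80 °C should eliminate HBr to the alkynoate, ethyl 3-(4-{2,6-bis(benzyloxy)-4-[(1Z)-3-ethoxy-1-(4-methoxyphenyl)-3-oxoprop-1-en-1-yl]oxyphenoxy}phenyl)prop-2-ynoate F9 (not isolated), to which 1 would add, and the sequence would come back to the route at 10.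

Step 2. The conjugate addition may be sluggish or reversible, because the phenoxide of 3 is a vinylogous carboxylate and alkynoate 4 is deactivated by its methoxy group. The fallback would place the oxidation first and would set out from 3. Dakin oxidation (H2O2, aq NaOH, 0 °C, under nitrogen, then acid) would give 2,6-bis(benzyloxy)benzene-1,4-diol F10. Its unhindered and more acidic 4-hydroxyl, now a far better nucleophile, should add to 4 (Cs2CO3 0.3 equiv, DMF, rt, under argon), while the hydroxyl between the two benzyloxy groups stays free. This would come back to the route at 7 and would replace steps 2 and 3.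

Further compounds
F1 | step 7 | (2Z)-3-[3,5-bis(benzyloxy)phenoxy]-3-(4-iodophenyl)prop-2-enoic acid | OC(=O)/C=C(\Oc1cc(OCc2ccccc2)cc(OCc3ccccc3)c1)c4ccc(I)cc4
F2 | step 7 | (2Z)-3-[3,5-bis(benzyloxy)phenoxy]-3-(4-iodophenyl)prop-2-enoyl chloride | ClC(=O)/C=C(\Oc1cc(OCc2ccccc2)cc(OCc3ccccc3)c1)c4ccc(I)cc4
F3 | step 7 | 5,7-bis(benzyloxy)-2-(4-iodophenyl)-4H-chromen-4-one | O=c1cc(-c2ccc(I)cc2)oc3cc(OCc4ccccc4)cc(OCc5ccccc5)c13
F4 | step 7 | ethyl (2Z)-3-(3,5-bis(benzyloxy)-4-{4-[5,7-bis(benzyloxy)-4-oxo-4H-chromen-2-yl]phenoxy}phenoxy)-3-(4-methoxyphenyl)prop-2-enoate | CCOC(=O)/C=C(\Oc1cc(OCc2ccccc2)c(Oc3ccc(-c4cc(=O)c5c(OCc6ccccc6)cc(OCc7ccccc7)cc5o4)cc3)c(OCc8ccccc8)c1)c9ccc(OC)cc9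
F5 | step 7 | (2Z)-3-(3,5-bis(benzyloxy)-4-{4-[5,7-bis(benzyloxy)-4-oxo-4H-chromen-2-yl]phenoxy}phenoxy)-3-(4-methoxyphenyl)prop-2-enoic acid | OC(=O)/C=C(\Oc1cc(OCc2ccccc2)c(Oc3ccc(-c4cc(=O)c5c(OCc6ccccc6)cc(OCc7ccccc7)cc5o4)cc3)c(OCc8ccccc8)c1)c9ccc(OC)cc9
F6 | step 7 | (2Z)-3-(3,5-bis(benzyloxy)-4-{4-[5,7-bis(benzyloxy)-4-oxo-4H-chromen-2-yl]phenoxy}phenoxy)-3-(4-methoxyphenyl)prop-2-enoyl chloride | ClC(=O)/C=C(\Oc1cc(OCc2ccccc2)c(Oc3ccc(-c4cc(=O)c5c(OCc6ccccc6)cc(OCc7ccccc7)cc5o4)cc3)c(OCc8ccccc8)c1)c9ccc(OC)cc9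
F7 | step 5 | ethyl (2Z)-3-[3,5-bis(benzyloxy)-4-(4-formylphenoxy)phenoxy]-3-(4-methoxyphenyl)prop-2-enoate | CCOC(=O)/C=C(\Oc1cc(OCc2ccccc2)c(Oc3ccc(C=O)cc3)c(OCc4ccccc4)c1)c5ccc(OC)cc5
F8 | step 5 | ethyl (2Z)-2-bromo-3-(4-{2,6-bis(benzyloxy)-4-[(1Z)-3-ethoxy-1-(4-methoxyphenyl)-3-oxoprop-1-en-1-yl]oxyphenoxy}phenyl)prop-2-enoate | CCOC(=O)/C=C(\Oc1cc(OCc2ccccc2)c(Oc3ccc(cc3)/C=C(\Br)C(=O)OCC)c(OCc4ccccc4)c1)c5ccc(OC)cc5
F9 | step 5 | ethyl 3-(4-{2,6-bis(benzyloxy)-4-[(1Z)-3-ethoxy-1-(4-methoxyphenyl)-3-oxoprop-1-en-1-yl]oxyphenoxy}phenyl)prop-2-ynoate | CCOC(=O)/C=C(\Oc1cc(OCc2ccccc2)c(Oc3ccc(cc3)C#CC(=O)OCC)c(OCc4ccccc4)c1)c5ccc(OC)cc5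
F10 | step 2 | 2,6-bis(benzyloxy)benzene-1,4-diol | Oc1cc(OCc2ccccc2)c(O)c(OCc3ccccc3)c1
A1 | direct plan | 1-[2,4-bis(benzyloxy)-6-hydroxyphenyl]ethan-1-one | CC(=O)c1c(O)cc(OCc2ccccc2)cc1OCc3ccccc3
A2 | direct plan | 1-[2,4-bis(benzyloxy)-3,6-dihydroxyphenyl]ethan-1-one | CC(=O)c1c(O)cc(OCc2ccccc2)c(O)c1OCc3ccccc3
A3 | direct plan | 5,7-bis(benzyloxy)-6-hydroxy-2-(4-methoxyphenyl)-4H-chromen-4-one | COc1ccc(-c2cc(=O)c3c(OCc4ccccc4)c(O)c(OCc5ccccc5)cc3o2)cc1
A4 | direct plan | 4-{[5,7-bis(benzyloxy)-2-(4-methoxyphenyl)-4-oxo-4H-chromen-6-yl]oxy}benzaldehyde | COc1ccc(-c2cc(=O)c3c(OCc4ccccc4)c(Oc5ccc(C=O)cc5)c(OCc6ccccc6)cc3o2)cc1
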